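How much of the substrate will the beta flask have turned into target by 19 min, and should you charge it as written or change something first? With little substrate, you want the answer from the runs already in hand.

| flask | substrate | partner | target | time |
|---|---|---|---|---|
| delta | 0.150 M | 0.450 M |  |  |
| zeta | 0.150 M | 0.450 M | 0.0750 M |  |
| alpha | 0.150 M | 1.40 M |  |  |
| epsilon | 0.450 M | 0.450 M |  |  |
| beta | 0.0600 M | 0.360 M |  | 19 min |

| run | time / min | [target] / M |
|---|---|---|
| delta run | 1.1 | 0.0114 |
| delta run | 3.3 | 0.0301 |
| delta run | 6.3 | 0.0494 |
| delta run | 9.9 | 0.0663 |
| delta run | 14 | 0.0796 |
| delta run | 19 | 0.0921 |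
| zeta run | 1.1 | 0.0861 |
| zeta run | 3.3 | 0.1038 |
| zeta run | 6.3 | 0.1231 |
| zeta run | 9.9 | 0.1390 |
| zeta run | 14 | 0.1517 |
| zeta run | 19 | 0.1626 |
| alpha run | 1.1 | 0.0780 |
| alpha run | 3.3 | 0.1278 |
| alpha run | 6.3 | 0.1384 |
| alpha run | 9.9 | 0.1359 |
| alpha run | 14 | 0.1305 |
| alpha run | 19 | 0.1237 |
| epsilon run | 1.1 | 0.0322 |
| epsilon run | 3.3 | 0.0802 |
| epsilon run | 6.3 | 0.1223 |
| epsilon run | 9.9 | 0.1550 |
| epsilon run | 14 | 0.1809 |
| epsilon run | 19 | 0.2018 |

(readings scatter by 4 × 10⁻⁴ M)

* the exponent of [partner] in the starting rate at the charge of the delta run (at the point where two percent of the substrate have become target)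
* the exponent of [substrate] in the starting rate at the charge of the delta run (at the point where two percent of the substrate have become target) (one fixed amount of target, the same in the runs compared)
* target in the beta run at 19 min, as a share of the substrate charged

- Overall: substrate + partner -> target.
- Constant volume, constant temperature.
- "The second partner" is partner.
- An order is taken over about fifteen percent of the charge, up and down.

Follow one substrate molecule. At the first reading, delta has turned 7.60% of its substrate, and epsilon, with 3.00 times the charge, 7.16%. I read an order in substrate of about 0.945, so at that reading the share turned in these two flasks hangs little on the substrate charge. Zeta, charged with target, gains 0.01110 M over that time against 0.0114 M in delta, so I see no effect of target on the start.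

That lets me treat the substrate as pseudo-first-order at a given partner level, taking partner at its average over the time reckoned, and one quantity serves: the exposure, minus the logarithm of the fraction of substrate still unturned. Alpha's exposure at the first reading, held against delta's, gives an order in partner of about 1.96, so exposure grows with time and with partner squared. Delta's reading at 3.3 min gives an exposure of 0.224, with partner averaging 0.435 M.

If about half of beta's substrate turns, its partner averages 0.345 M. Scaling gives an exposure of 0.811, which is a share of 55.6% before any loss of target. Alpha's target does fall late, from 0.1384 M to 0.1237 M, so I expect a little less.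

The forecast gives orders of 2 in partner and 1 in substrate, and 52%, which is lower than my share: “Subtracting about 1.5% lost leaves about 52%”. On either figure I would charge beta as written.

The flask gives 53.2%, with orders of 2.0 in partner and 1.0 in substrate, and the path to homo dimer makes no difference to that share.

    substrate + 2 partner → target + partner (0.3690 M⁻² min⁻¹)
    2 substrate → homo dimer (0.01548 M⁻¹ min⁻¹)
    target + partner → side product (0.008700 M⁻¹ min⁻¹)

Now use the exposure on alpha. A quarter turned means an exposure of 0.288. Delta's exposure per minute, scaled by partner squared to alpha's charge, is 0.703 min⁻¹. That puts a quarter of alpha's substrate at 0.409 min, and in the alpha run the target made comes to that quarter of the substrate charged at 0.411 min.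

(The runs were computed for an exercise, and the scatter is random.)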